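**Retrosynthetic overview**

1. Numbering: ring O1–O2–C3–C4–C5, side chain C1′–C15′ on C5. The last C–C bond made is C5′–C6′ (alkyl CH2 to allylic CH2), which divides the target into the dioxolane alkene 18 and the racemic 1,4-dien-3-yl phosphate 26.
2. Key step: one-pot anti-Markovnikov hydroboration of the vinyl group of 18, then copper-catalysed anti-SN2′ attack on the vinyl group of 26. Two alkene CH2 termini of like polarity are joined by reversing the polarity of one; the same operation creates the 7′E alkene and brings the 7′,9′-diene into conjugation.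
3. Enabling feature: C6′ is the terminus of the C6′–C10′ pentadienyl unit, so a leaving group on the doubly allylic C8′ makes it an SN2′ acceptor; C5′ ends an unbranched (CH2)5 tether from C5; and the O1–O2 bond is flanked by the fully substituted C3 and C5 (no α-H, shielded), so the peroxide should tolerate borane, borate and Cu(I).
4. Dioxolane 18: the C5–O bond comes from a Sharpless epoxide → 1,3-diol → oxetane → H2O2 opening with inversion; C3 comes from a peroxyhemiketal → peroxycarbenium ion → silyl ketene acetal addition. Ring order: epoxide (step 3), oxetane (step 7), 1,2-dioxolane (step 11, complete before the union).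
5. Phosphate 26: acrolein + ethynylmagnesium bromide, copper coupling with (Z)-pentenyl bromide, Red-Al trans-reduction, phosphorylation.

Key step: step 18

Remark on the chemistry: the target SMILES is read as (3R,5S), with the 3- and 5-methyl groups trans across the dioxolane. Compounds 8–13 are carried as mixtures at the carbinol carbon, which becomes the ketone/ketal carbon and is only set in step 12.

**Route**

Step 1
Reactants: 1 5-bromopent-1-ene; 2 ethyl but-2-ynoate
Product: 4 ethyl (2E)-3-methylocta-2,7-dienoate, via pent-4-enylmagnesium bromide 3 (not isolated)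
Conditions: Mg, THF, rt; then CuBr·SMe2 (10 mol %), 2, THF, −78 °C; pH 7 buffer quench at −78 °C
Reagents that add atoms: none
Why: Copper-catalysed syn-carbometalation (conjugate addition of a Grignard reagent to an ynoate) places the pentenyl group trans to the ester, and cold protonation before allenoate equilibration should give the E-enoate.

Step 2
Reactants: 4 ethyl (2E)-3-methylocta-2,7-dienoate
Product: 5 (2E)-3-methylocta-2,7-dien-1-ol
Conditions: DIBAL-H (2.2 equiv), CH2Cl2, −78 → 0 °C; Rochelle salt
Reagents that add atoms: none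
Why: DIBAL-H 1,2-reduction of an α,β-unsaturated ester stops cleanly at the allylic alcohol without touching either alkene.

Step 3
Reactants: 5 (2E)-3-methylocta-2,7-dien-1-ol
Product: 6 [(2R,3R)-3-methyl-3-(pent-4-en-1-yl)oxiran-2-yl]methanol
Conditions: Ti(OiPr)4 (10 mol %), D-(−)-diethyl tartrate (12 mol %), t-BuOOH (2 equiv, decane), 4 Å MS, CH2Cl2, −20 °C
Reagents that add atoms: tert-butyl hydroperoxide, CC(C)(C)OO
Why: Sharpless asymmetric epoxidation; D-(−)-tartrate should direct oxygen to the face giving the (2R,3R)-epoxide (the mirror image of the series obtained from (E)-3-methylalk-2-en-1-ols with the L-(+)-ester), which fixes the tertiary C–O centre, and the isolated vinyl group is not epoxidised.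

Step 4
Reactants: 6 [(2R,3R)-3-methyl-3-(pent-4-en-1-yl)oxiran-2-yl]methanol
Product: 7 (2S,3R)-3-methyl-3-(pent-4-en-1-yl)oxirane-2-carbaldehyde
Conditions: PhI(OAc)2 (1.1 equiv), TEMPO (10 mol %), CH2Cl2, rt
Reagents that add atoms: none
Why: TEMPO/PhI(OAc)2 oxidation of a primary alcohol is neutral enough to leave the epoxide and the alkene alone (the descriptor at C2 changes only through CIP priority).

Step 5
Reactants: 7 (2S,3R)-3-methyl-3-(pent-4-en-1-yl)oxirane-2-carbaldehyde
Product: 8 1-[(2R,3R)-3-methyl-3-(pent-4-en-1-yl)oxiran-2-yl]ethan-1-ol (both carbinol epimers)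
Conditions: MeMgBr (1.2 equiv), THF, −78 °C; pH 7 buffer
Reagents that add atoms: methylmagnesium bromide, C[Mg]Br
Why: Grignard 1,2-addition to the aldehyde is much faster than epoxide opening at −78 °C; the new carbinol centre need not be controlled because it is oxidised in step 10.

Step 6
Reactants: 8 1-[(2R,3R)-3-methyl-3-(pent-4-en-1-yl)oxiran-2-yl]ethan-1-ol
Product: 9 (4R)-4-methylnon-8-ene-2,4-diol (C2 epimers)
Conditions: Red-Al (2.5 equiv), THF, 0 °C → rt; Rochelle salt
Reagents that add atoms: none
Why: Alkoxyaluminate-directed hydride delivery to C2 of a 2,3-epoxy alcohol (also the only non-quaternary epoxide carbon) should give the 1,3-diol and leaves the tertiary C–O bond, and so its configuration, intact.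

Step 7
Reactants: 9 (4R)-4-methylnon-8-ene-2,4-diol
Product: 11 (2R)-2,4-dimethyl-2-(pent-4-en-1-yl)oxetane, via secondary tosylate 10 (not isolated)
Conditions: TsCl (1.1 equiv), pyridine, DMAP (cat.), CH2Cl2, 0 °C → rt; then KOt-Bu (1.5 equiv), THF, 0 → 40 °C
Reagents that add atoms: none
Why: Selective sulfonylation of the less hindered secondary hydroxyl followed by 4-exo-tet Williamson closure by the tertiary alkoxide forms the oxetane with inversion only at the secondary carbon, so the tertiary centre stays R.

Step 8
Reactants: 11 (2R)-2,4-dimethyl-2-(pent-4-en-1-yl)oxetane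
Product: 12 (4S)-4-hydroperoxy-4-methylnon-8-en-2-ol (C2 epimers)
Conditions: anhydrous ethereal H2O2 (10 equiv), TMSOTf (0.2 equiv), Et2O, −78 → −20 °C
Reagents that add atoms: hydrogen peroxide, OO
Why: Lewis-acid-activated oxetanes are opened by hydrogen peroxide at the more substituted carbon with inversion (backside attack on the activated C–O bond), which should install the tertiary C–OOH centre as S, the future C5.

Step 9
Reactants: 12 (4S)-4-hydroperoxy-4-methylnon-8-en-2-ol
Product: 13 (4S)-4-[(2-methoxypropan-2-yl)peroxy]-4-methylnon-8-en-2-ol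
Conditions: 2-methoxypropene (1.05 equiv), PPTS (5 mol %), CH2Cl2, −20 °C
Reagents that add atoms: 2-methoxypropene, C=C(C)OC
Why: Acid-catalysed ketalisation with an enol ether; the terminal oxygen of the hydroperoxide is less hindered and more nucleophilic (α-effect) than the secondary alcohol and gives the more acid-stable peroxyketal, so one equivalent should cap only the OOH group.

Step 10
Reactants: 13 (4S)-4-[(2-methoxypropan-2-yl)peroxy]-4-methylnon-8-en-2-ol
Product: 14 (4S)-4-[(2-methoxypropan-2-yl)peroxy]-4-methylnon-8-en-2-one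
Conditions: Dess–Martin periodinane (1.3 equiv), pyridine, CH2Cl2, 0 °C → rt
Reagents that add atoms: none
Why: Buffered Dess–Martin oxidation of a secondary alcohol tolerates dialkyl peroxyketals and alkenes, and both carbinol epimers converge on one ketone.

Step 11
Reactants: 14 (4S)-4-[(2-methoxypropan-2-yl)peroxy]-4-methylnon-8-en-2-one
Product: 16 (5S)-3-methoxy-3,5-dimethyl-5-(pent-4-en-1-yl)-1,2-dioxolane, via dioxolan-3-ol 15 (not isolated)
Conditions: TsOH·H2O (10 mol %), MeOH, 0 °C → rt
Reagents that add atoms: methanol, CO
Why: Acid methanolysis removes the peroxyketal, the freed β-hydroperoxy ketone closes to the five-membered peroxyhemiketal (5-exo-trig addition of OOH to the carbonyl), and ketal exchange with methanol gives the 3-methoxydioxolane as a C3 mixture that is of no consequence.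

Step 12
Reactants: 16 (5S)-3-methoxy-3,5-dimethyl-5-(pent-4-en-1-yl)-1,2-dioxolane; 17 tert-butyl[(1-methoxyethenyl)oxy]dimethylsilane
Product: 18 methyl 2-[(3R,5S)-3,5-dimethyl-5-(pent-4-en-1-yl)-1,2-dioxolan-3-yl]acetate
Conditions: TMSOTf (20 mol %), CH2Cl2, −78 °C; chromatographic separation from the (3S,5S)-epimer
Reagents that add atoms: none
Why: Mukaiyama-type addition of a silyl ketene acetal to the peroxycarbenium ion formed by loss of methoxide; attack anti to the larger pentenyl group on C5 should favour, though only modestly, the 3R epimer (CH2CO2Me trans to the chain, methyls trans), so the epimers are to be separated here.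

Step 13
Reactants: 19 acrolein; 20 ethynylmagnesium bromide
Product: 21 pent-1-en-4-yn-3-ol (racemic)
Conditions: THF, −78 → 0 °C; pH 7 buffer
Reagents that add atoms: none
Why: Alkynyl Grignard reagents add 1,2 to acrolein to give the vinyl ethynyl carbinol.

Step 14
Reactants: 22 (2Z)-pent-2-en-1-ol
Product: 23 (2Z)-1-bromopent-2-ene
Conditions: PBr3 (0.4 equiv), pyridine (cat.), Et2O, −20 → 0 °C
Reagents that add atoms: phosphorus tribromide, BrP(Br)Br
Why: Cold PBr3 bromination of a primary allylic alcohol proceeds by SN2 displacement of the phosphite ester and should keep the Z geometry.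

Step 15
Reactants: 21 pent-1-en-4-yn-3-ol; 23 (2Z)-1-bromopent-2-ene
Product: 24 (7Z)-deca-1,7-dien-4-yn-3-ol (racemic)
Conditions: CuI (10 mol %), K2CO3 (1.5 equiv), n-Bu4NI (10 mol %), DMF, rt
Reagents that add atoms: none
Why: Copper-acetylide alkylation of a terminal alkyne with a primary allylic halide gives the skipped enyne by direct substitution with retention of the Z alkene and tolerates the free carbinol.

Step 16
Reactants: 24 (7Z)-deca-1,7-dien-4-yn-3-ol
Product: 25 (4E,7Z)-deca-1,4,7-trien-3-ol (racemic)
Conditions: Red-Al (2.2 equiv), THF, 0 °C; Rochelle salt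
Reagents that add atoms: none
Why: Alkoxide-directed trans-hydroalumination of a propargylic alcohol and protonolysis give the E-allylic alcohol only, while the unactivated vinyl and Z-alkene are not reduced.

Step 17
Reactants: 25 (4E,7Z)-deca-1,4,7-trien-3-ol
Product: 26 diethyl (4E,7Z)-deca-1,4,7-trien-3-yl phosphate (racemic)
Conditions: ClP(O)(OEt)2 (1.2 equiv), pyridine, DMAP (cat.), CH2Cl2, 0 °C; filtered through Et3N-deactivated silica and used at once
Reagents that add atoms: diethyl chlorophosphate, CCOP(=O)(Cl)OCC
Why: O-phosphorylation of a secondary alcohol under mild base; the doubly allylic phosphate is expected to be labile and is therefore not stored.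

Step 18
Reactants: 18 methyl 2-[(3R,5S)-3,5-dimethyl-5-(pent-4-en-1-yl)-1,2-dioxolan-3-yl]acetate; 26 diethyl (4E,7Z)-deca-1,4,7-trien-3-yl phosphate
Product: 28 methyl 2-[(3R,5S)-3,5-dimethyl-5-[(7E,9E,12Z)-pentadeca-7,9,12-trien-1-yl]-1,2-dioxolan-3-yl]acetate, via B-alkyl-9-BBN 27 (not isolated)
Conditions: 9-BBN-H (0.98 equiv), THF, 0 °C → rt; then KOt-Bu (0.95 equiv), CuOAc (10 mol %), 26 (1.2 equiv), THF, 40 °C, dark, argon
Reagents that add atoms: none
Why: 9-BBN adds anti-Markovnikov to the only alkene of 18 to give the primary borane 27, which KOt-Bu turns into a borate that passes its primary alkyl group to copper; the alkylcopper species then attacks the unhindered vinyl terminus of 26 anti to the phosphate (oxidative addition to a σ-allyl copper(III), then reductive elimination), forming C5′–C6′ as the phosphate leaves C8′. The closest known reaction type is the copper-catalysed γ-selective, anti-stereospecific allyl–alkyl coupling of B-alkyl-9-BBN reagents with secondary allylic phosphates. No ring is closed and no stereocentre is created: the carbinol centre of racemic 26 is destroyed, and the new C7′=C8′ bond should be E because the anti-SN2′ transition state keeps the alkenyl substituent on C8′ away from the incoming chain to avoid A(1,3) strain, while the 9′E and 12′Z alkenes are not touched. The step needs γ-selectivity for the CH2 terminus over the substituted γ′-carbon and over direct α-attack, which the lower substitution of the vinyl group and the intrinsic γ-preference of the copper–borate system should secure. It also needs chemoselectivity over the O1–O2 bond and the ester: the peroxide is a di-tert-alkyl peroxide shielded by C3 and C5 and lacking α-hydrogens, and borane is kept in slight excess over KOt-Bu so that no free alkoxide can enolise the ester and open the ring by retro-oxa-Michael reaction.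

Step 19
Reactants: 28 methyl 2-[(3R,5S)-3,5-dimethyl-5-[(7E,9E,12Z)-pentadeca-7,9,12-trien-1-yl]-1,2-dioxolan-3-yl]acetate
Product: 29 2-[(3R,5S)-3,5-dimethyl-5-[(7E,9E,12Z)-pentadeca-7,9,12-trien-1-yl]-1,2-dioxolan-3-yl]acetic acid
Conditions: LiOH·H2O (3 equiv), THF/H2O (3:1), 0 °C → rt; then 1 M HCl to pH 3–4 at 0 °C
Reagents that add atoms: lithium hydroxide, [Li+].[OH-]
Why: Saponification by acyl attack of hydroxide is faster than α-deprotonation, so the β-peroxy ester should be hydrolysed without retro-oxa-Michael opening, and the quaternary C3 and C5 cannot epimerise.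

**Compound list**

1 | 5-bromopent-1-ene | C=CCCCBr | starting material
2 | ethyl but-2-ynoate | CC#CC(=O)OCC | starting material
3 | pent-4-enylmagnesium bromide | C=CCCC[Mg]Br | intermediate (not isolated)
4 | ethyl (2E)-3-methylocta-2,7-dienoate | C=CCCC/C(C)=C/C(=O)OCC | intermediate
5 | (2E)-3-methylocta-2,7-dien-1-ol | C=CCCC/C(C)=C/CO | intermediate
6 | [(2R,3R)-3-methyl-3-(pent-4-en-1-yl)oxiran-2-yl]methanol | OC[C@H]1O[C@]1(C)CCCC=C | intermediate
7 | (2S,3R)-3-methyl-3-(pent-4-en-1-yl)oxirane-2-carbaldehyde | O=C[C@H]1O[C@]1(C)CCCC=C | intermediate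
8 | 1-[(2R,3R)-3-methyl-3-(pent-4-en-1-yl)oxiran-2-yl]ethan-1-ol (carbinol epimers) | CC(O)[C@H]1O[C@]1(C)CCCC=C | intermediate
9 | (4R)-4-methylnon-8-ene-2,4-diol (C2 epimers) | C=CCCC[C@@](C)(O)CC(C)O | intermediate
10 | (4R)-4-hydroxy-4-methylnon-8-en-2-yl 4-methylbenzenesulfonate (secondary tosylate) | C=CCCC[C@@](C)(O)CC(C)OS(=O)(=O)c1ccc(C)cc1 | intermediate (not isolated)
11 | (2R)-2,4-dimethyl-2-(pent-4-en-1-yl)oxetane (C4 epimers) | C=CCCC[C@]1(C)CC(C)O1 | intermediate
12 | (4S)-4-hydroperoxy-4-methylnon-8-en-2-ol (C2 epimers) | C=CCCC[C@](C)(OO)CC(C)O | intermediate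
13 | (4S)-4-[(2-methoxypropan-2-yl)peroxy]-4-methylnon-8-en-2-ol | C=CCCC[C@](C)(OOC(C)(C)OC)CC(C)O | intermediate
14 | (4S)-4-[(2-methoxypropan-2-yl)peroxy]-4-methylnon-8-en-2-one | C=CCCC[C@](C)(OOC(C)(C)OC)CC(C)=O | intermediate
15 | (5S)-3,5-dimethyl-5-(pent-4-en-1-yl)-1,2-dioxolan-3-ol (C3 epimers) | C=CCCC[C@@]1(C)CC(C)(O)OO1 | intermediate (not isolated)
16 | (5S)-3-methoxy-3,5-dimethyl-5-(pent-4-en-1-yl)-1,2-dioxolane (C3 epimers) | C=CCCC[C@@]1(C)CC(C)(OC)OO1 | intermediate
17 | tert-butyl[(1-methoxyethenyl)oxy]dimethylsilane | C=C(OC)O[Si](C)(C)C(C)(C)C | starting material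
18 | methyl 2-[(3R,5S)-3,5-dimethyl-5-(pent-4-en-1-yl)-1,2-dioxolan-3-yl]acetate | C=CCCC[C@@]1(C)C[C@](C)(CC(=O)OC)OO1 | intermediate
19 | acrolein | C=CC=O | starting material
20 | ethynylmagnesium bromide | C#C[Mg]Br | starting material
21 | pent-1-en-4-yn-3-ol (racemic) | C=CC(O)C#C | intermediate
22 | (2Z)-pent-2-en-1-ol | CC/C=C\CO | starting material
23 | (2Z)-1-bromopent-2-ene | CC/C=C\CBr | intermediate
24 | (7Z)-deca-1,7-dien-4-yn-3-ol (racemic) | C=CC(O)C#CC/C=C\CC | intermediate
25 | (4E,7Z)-deca-1,4,7-trien-3-ol (racemic) | C=CC(O)/C=C/C/C=C\CC | intermediate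
26 | diethyl (4E,7Z)-deca-1,4,7-trien-3-yl phosphate (racemic) | C=CC(OP(=O)(OCC)OCC)/C=C/C/C=C\CC | intermediate
27 | methyl 2-[(3R,5S)-5-[5-(9-borabicyclo[3.3.1]nonan-9-yl)pentyl]-3,5-dimethyl-1,2-dioxolan-3-yl]acetate (B-alkyl-9-BBN) | C1CCC2CCCC1B2CCCCC[C@@]1(C)C[C@](C)(CC(=O)OC)OO1 | intermediate (not isolated)
28 | methyl 2-[(3R,5S)-3,5-dimethyl-5-[(7E,9E,12Z)-pentadeca-7,9,12-trien-1-yl]-1,2-dioxolan-3-yl]acetate | CC/C=C\C/C=C/C=C/CCCCCC[C@@]1(C)C[C@](C)(CC(=O)OC)OO1 | intermediate
29 | 2-[(3R,5S)-3,5-dimethyl-5-[(7E,9E,12Z)-pentadeca-7,9,12-trien-1-yl]-1,2-dioxolan-3-yl]acetic acid | CC/C=C\C/C=C/C=C/CCCCCC[C@@]1(C)C[C@](C)(CC(=O)O)OO1 | target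

**Step count and risks**

Total step count: 19. Longest linear sequence: 14 steps (steps 1–12, 18, 19).

Steps most likely to fail:

1. Step 18. The doubly allylic phosphate may ionise or undergo a 1,3-phosphate shift before coupling, which would divert copper to the internal position and give a branched skipped triene. Attack at the substituted γ′-terminus and single-electron reduction of the O–O bond by Cu(I) are further failure modes. The fallback sets out from 18 and 25 and comes back at 28. Hydroboration of 18 with 9-BBN-H and oxidation with NaBO3 should give the alcohol methyl 2-[(3R,5S)-5-(5-hydroxypentyl)-3,5-dimethyl-1,2-dioxolan-3-yl]acetate F1, and I2/PPh3/imidazole should convert it into the iodide methyl 2-[(3R,5S)-5-(5-iodopentyl)-3,5-dimethyl-1,2-dioxolan-3-yl]acetate F2. Alcohol 25 is acylated with methyl chloroformate and pyridine to the stable carbonate (4E,7Z)-deca-1,4,7-trien-3-yl methyl carbonate F3. A nickel-catalysed reductive allylation of the alkyl iodide with the allylic carbonate (NiCl2·glyme, a bipyridine ligand, Zn, MgCl2, DMA, rt) then joins F2 and F3 as two electrophiles. The π-pentadienyl nickel intermediate should couple at its unsubstituted terminus to give the linear E,E-diene 28.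

2. Step 12. Methyl and CH2R on C5 may be too similar to bias the face of the planar peroxycarbenium ion, so the C3 epimers could form in nearly equal amounts; Lewis-acid-induced fragmentation of the peroxide is a second failure mode. The fallback sets out from 14 and comes back at 18. A Horner–Wadsworth–Emmons reaction of 14 with trimethyl phosphonoacetate under Masamune–Roush conditions (LiCl, DBU, MeCN) should give the enoate methyl (5S)-5-[(2-methoxypropan-2-yl)peroxy]-3,5-dimethyldeca-2,9-dienoate F4 (either alkene geometry serves). Aqueous acetic acid should free the hydroperoxide methyl (5S)-5-hydroperoxy-3,5-dimethyldeca-2,9-dienoate F5. Diethylamine in 2,2,2-trifluoroethanol should then close the ring by 5-exo-trig oxa-Michael addition to give 18. Because this closure is reversible, the unwanted C3 epimer can be resubmitted to the same conditions and re-equilibrated.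

3. Step 9. The secondary alcohol may compete with the hydroperoxide for the enol ether, giving mixtures of mono- and bis-ketals that cannot be oxidised selectively. The fallback sets out from 12 and comes back at 13. Excess 2-methoxypropene with PPTS should ketalise both hydroxyl groups to give (4S)-2-[(2-methoxypropan-2-yl)oxy]-4-[(2-methoxypropan-2-yl)peroxy]-4-methylnon-8-ene F6. Brief methanolysis (PPTS, MeOH, −20 °C) should then cleave only the far more acid-labile alkyl ketal and release 13.

**Further compounds**

F1 | step 18 | methyl 2-[(3R,5S)-5-(5-hydroxypentyl)-3,5-dimethyl-1,2-dioxolan-3-yl]acetate | OCCCCC[C@@]1(C)C[C@](C)(CC(=O)OC)OO1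
F2 | step 18 | methyl 2-[(3R,5S)-5-(5-iodopentyl)-3,5-dimethyl-1,2-dioxolan-3-yl]acetate | ICCCCC[C@@]1(C)C[C@](C)(CC(=O)OC)OO1
F3 | step 18 | (4E,7Z)-deca-1,4,7-trien-3-yl methyl carbonate | C=CC(OC(=O)OC)/C=C/C/C=C\CC
F4 | step 12 | methyl (5S)-5-[(2-methoxypropan-2-yl)peroxy]-3,5-dimethyldeca-2,9-dienoate | C=CCCC[C@](C)(OOC(C)(C)OC)CC(C)=CC(=O)OC
F5 | step 12 | methyl (5S)-5-hydroperoxy-3,5-dimethyldeca-2,9-dienoate | C=CCCC[C@](C)(OO)CC(C)=CC(=O)OC
F6 | step 9 | (4S)-2-[(2-methoxypropan-2-yl)oxy]-4-[(2-methoxypropan-2-yl)peroxy]-4-methylnon-8-ene | C=CCCC[C@](C)(OOC(C)(C)OC)CC(C)OC(C)(C)OC
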